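**Plan**
- Retrosynthesis first removes the benzyl group from the ring A phenol. It then opens the benzofuran at O1'–C2' and C3'–C3a', giving a C5-ethynyl group on ring B and an ortho-iodophenol made from dihydroconiferyl alcohol. It then cuts C2–C3 of the dihydrobenzofuran and finally the O1–CH2 ether bond.
- Enabling feature: in the dihydrobenzofuran (O1, C2, C3 fused to benzo ring B; guaiacyl ring A on C2), C3 is benzylic to ring B and carries a CH2OH that can stand as an ester, so C3 can become a donor–acceptor carbenoid carbon. C2 is the CH2 of an O1–CH2–ring A ether, and its C–H lies five atoms from C3 and is activated by O1 and ring A.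
- Forward order: O1–C2 ether, arylacetate, diazo ester, dihydrofuran ring by C2–C3 insertion, ester to CH2OH, ethynyl group at C5, benzofuran ring by coupling/cyclisation with the iodophenol, debenzylation.
- Stereochemistry: C2 is set by the chiral dirhodium carboxylate during the insertion. C3 is set by methoxide equilibration to the trans ester in the same pot. After the ester is reduced, C3 can no longer epimerise.
- Protecting group: the ring A phenol is carried as a benzyl ether, because it must survive methoxide; a free or base-labile para-oxygen would open the ring at C2 under the equilibration conditions.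

Key step: step 6

Assumption: the N-phthaloyl-tert-leucinate dirhodium catalysts are taken to give 2R with the (S)-ligand in this class of insertion, so the (R)-ligand complex is specified for 2S; if a trial on 7 shows the opposite sense, the antipodal complex is used with nothing else changed.

**Route**

Step 1
Reactants: 1 [4-(benzyloxy)-3-methoxyphenyl]methanol
Product: 2 1-(benzyloxy)-4-(chloromethyl)-2-methoxybenzene
Conditions: SOCl2 (1.2 equiv), CH2Cl2, 0 °C → rt
Reagents that add atoms: thionyl chloride, O=S(Cl)Cl
Why: Chlorodehydroxylation of an electron-rich benzylic alcohol through its chlorosulfite (nucleophilic substitution) should be fast at 0 °C and leave the aryl benzyl ether untouched.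

Step 2
Reactants: 3 5-bromo-2-hydroxy-3-methoxybenzaldehyde; 2 1-(benzyloxy)-4-(chloromethyl)-2-methoxybenzene
Product: 4 2-{[4-(benzyloxy)-3-methoxybenzyl]oxy}-5-bromo-3-methoxybenzaldehyde
Conditions: K2CO3, DMF, 60 °C
Reagents that add atoms: none
Why: Williamson ether synthesis, in which the acidic phenol (ortho-formyl, para-bromo) is deprotonated by carbonate and displaces chloride from the reactive 4-alkoxybenzyl chloride by SN2.

Step 3
Reactants: 4 2-{[4-(benzyloxy)-3-methoxybenzyl]oxy}-5-bromo-3-methoxybenzaldehyde
Product: 5 1-{[4-(benzyloxy)-3-methoxybenzyl]oxy}-4-bromo-2-methoxy-6-(2-methoxyethenyl)benzene (E/Z mixture)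
Conditions: MeOCH2PPh3Cl, KOtBu, THF, 0 °C → rt
Reagents that add atoms: (methoxymethyl)triphenylphosphonium chloride, COC[P+](c1ccccc1)(c1ccccc1)c1ccccc1.[Cl-]
Why: Wittig olefination of the aryl aldehyde with the non-stabilised methoxymethylene ylide adds the one carbon needed, and the E/Z mixture is of no consequence because both isomers converge in step 4.

Step 4
Reactants: 5 1-{[4-(benzyloxy)-3-methoxybenzyl]oxy}-4-bromo-2-methoxy-6-(2-methoxyethenyl)benzene
Product: 6 methyl 2-(2-{[4-(benzyloxy)-3-methoxybenzyl]oxy}-5-bromo-3-methoxyphenyl)acetate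
Conditions: pyridinium chlorochromate [C5H5NH][CrO3Cl] (hexavalent chromium), NaOAc, 4 Å molecular sieves, CH2Cl2, rt
Reagents that add atoms: pyridinium chlorochromate, [O-][Cr](=O)(=O)Cl.c1cc[nH+]cc1
Why: Chlorochromate oxidation of an enol ether to the ester is a known reaction in which the chromium oxidant attacks the electron-rich double bond and a 1,2-hydride shift in the resulting oxocarbenium chromate gives the methyl ester directly, under buffered conditions that should spare the acid-sensitive dialkoxybenzyl aryl ether and the aryl bromide.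

Step 5
Reactants: 6 methyl 2-(2-{[4-(benzyloxy)-3-methoxybenzyl]oxy}-5-bromo-3-methoxyphenyl)acetate
Product: 7 methyl 2-(2-{[4-(benzyloxy)-3-methoxybenzyl]oxy}-5-bromo-3-methoxyphenyl)-2-diazoacetate
Conditions: 4-acetamidobenzenesulfonyl azide, DBU, MeCN, 0 °C → rt
Reagents that add atoms: 4-acetamidobenzenesulfonyl azide, CC(=O)Nc1ccc(cc1)S(=O)(=O)N=[N+]=[N-]
Why: Regitz diazo transfer to the DBU-generated enolate of the benzylic ester is the standard preparation of aryldiazoacetates and tolerates ortho-alkoxy substituents and aryl halides.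

Step 6
Reactants: 7 methyl 2-(2-{[4-(benzyloxy)-3-methoxybenzyl]oxy}-5-bromo-3-methoxyphenyl)-2-diazoacetate
Product: 9 methyl (2S,3S)-2-[4-(benzyloxy)-3-methoxyphenyl]-5-bromo-7-methoxy-2,3-dihydrobenzofuran-3-carboxylate (trans), via cis ester 8 (not isolated)
Conditions: Rh2(R-PTTL)4 {dirhodium tetrakis[N-phthaloyl-(R)-tert-leucinate], divalent rhodium} (1 mol %), toluene, −60 °C; then NaOMe (0.3 equiv), MeOH, −60 °C → rt; AcOH quench
Reagents that add atoms: none
Why: The divalent-rhodium carboxylate expels N2 from 7 to give a donor–acceptor rhodium carbenoid at C3 (donor ring B, acceptor CO2Me), which inserts through a concerted, asynchronous three-centre transition state with hydride-transfer character into one of the two enantiotopic C–H bonds of the O1–CH2–ring A ether and so forms the C2–C3 bond. The closest known reaction type is the dirhodium-catalysed enantioselective intramolecular C–H insertion of aryldiazoacetates into benzylic ether C–H bonds, which delivers cis-2-aryl-2,3-dihydrobenzofuran-3-carboxylates, followed by base epimerisation of such esters. The dihydrofuran ring closes by 1,5-C–H insertion, the carbenoid carbon C3 and the inserting carbon C2 being the two ends of the five-atom chain C3–C3a–C7a–O1–C2. C2 is set by the chiral N-phthaloyl-tert-leucinate ligand sphere, which selects one of the two enantiotopic hydrogens (the (R)-ligand complex for 2S), whereas C3 is formed cis (8) under kinetic control and is then turned trans by NaOMe through enolisation of the benzylic ester and reprotonation, C2 having no acidic hydrogen and staying fixed. The step needs site selectivity for this C–H bond over carbene dimerisation, aromatic cycloaddition and other C–H bonds; this is secured by stabilisation of the developing positive charge at C2 by O1 and electron-rich ring A, by a five-membered geometry that no other activated C–H bond (ring B OMe, distal OCH2Ph) can reach, and by low temperature and dilution. The aryl bromide and both benzyl-type ethers are inert to the carbenoid and to catalytic methoxide.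

Step 7
Reactants: 9 methyl (2S,3S)-2-[4-(benzyloxy)-3-methoxyphenyl]-5-bromo-7-methoxy-2,3-dihydrobenzofuran-3-carboxylate
Product: 10 {(2S,3R)-2-[4-(benzyloxy)-3-methoxyphenyl]-5-bromo-7-methoxy-2,3-dihydrobenzofuran-3-yl}methanol
Conditions: LiBH4, THF, 0 °C → rt
Reagents that add atoms: none
Why: Chemoselective hydride reduction of the ester by LiBH4 gives the primary alcohol without touching the aryl bromide or the ethers; the spatial arrangement is unchanged (the descriptor at C3 changes from S to R only through the priority rules) and C3 is no longer epimerisable afterwards.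

Step 8
Reactants: 10 {(2S,3R)-2-[4-(benzyloxy)-3-methoxyphenyl]-5-bromo-7-methoxy-2,3-dihydrobenzofuran-3-yl}methanol
Product: 11 {(2S,3R)-2-[4-(benzyloxy)-3-methoxyphenyl]-7-methoxy-5-[(trimethylsilyl)ethynyl]-2,3-dihydrobenzofuran-3-yl}methanol
Conditions: ethynyltrimethylsilane, PdCl2(PhCN)2 (3 mol %), P(t-Bu)3·HBF4 (6 mol %), CuI (2 mol %), i-Pr2NH, 1,4-dioxane, rt → 40 °C
Reagents that add atoms: ethynyltrimethylsilane, C#C[Si](C)(C)C
Why: Sonogashira coupling, in which the bulky electron-rich phosphine allows oxidative addition of the unhindered but electron-rich aryl bromide near room temperature and the free primary alcohol is tolerated.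

Step 9
Reactants: 11 {(2S,3R)-2-[4-(benzyloxy)-3-methoxyphenyl]-7-methoxy-5-[(trimethylsilyl)ethynyl]-2,3-dihydrobenzofuran-3-yl}methanol
Product: 12 {(2S,3R)-2-[4-(benzyloxy)-3-methoxyphenyl]-5-ethynyl-7-methoxy-2,3-dihydrobenzofuran-3-yl}methanol
Conditions: K2CO3 (0.2 equiv), MeOH/THF, rt
Reagents that add atoms: none
Why: Base-catalysed methanolysis of the alkynyl C–Si bond (protiodesilylation) is mild enough to leave the benzyl ether and both stereocentres unaffected.

Step 10
Reactants: 13 4-(3-hydroxypropyl)-2-methoxyphenol (dihydroconiferyl alcohol)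
Product: 14 4-(3-hydroxypropyl)-2-iodo-6-methoxyphenol
Conditions: I2, KI, NaHCO3, THF/H2O, 0 °C → rt
Reagents that add atoms: iodine, II
Why: Electrophilic aromatic iodination of the phenoxide goes to the only free position ortho to the hydroxyl, the para position being blocked by the propanol chain.

Step 11
Reactants: 12 {(2S,3R)-2-[4-(benzyloxy)-3-methoxyphenyl]-5-ethynyl-7-methoxy-2,3-dihydrobenzofuran-3-yl}methanol; 14 4-(3-hydroxypropyl)-2-iodo-6-methoxyphenol
Product: 16 3-{2-[(2S,3R)-2-[4-(benzyloxy)-3-methoxyphenyl]-3-(hydroxymethyl)-7-methoxy-2,3-dihydrobenzofuran-5-yl]-7-methoxybenzofuran-5-yl}propan-1-ol, via alkynylphenol 15 (not isolated)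
Conditions: PdCl2(PPh3)2 (5 mol %), CuI (5 mol %), Et3N, DMF, 60 °C, degassed
Reagents that add atoms: none
Why: Sonogashira coupling of the ortho-iodophenol with the terminal alkyne, followed in the same pot by 5-endo-dig attack of the phenol oxygen on the metal-activated alkyne (Castro–Stephens/Larock-type heteroannulation), is an established one-pot entry to 2-arylbenzofurans and tolerates free hydroxyl groups.

Step 12
Reactants: 16 3-{2-[(2S,3R)-2-[4-(benzyloxy)-3-methoxyphenyl]-3-(hydroxymethyl)-7-methoxy-2,3-dihydrobenzofuran-5-yl]-7-methoxybenzofuran-5-yl}propan-1-ol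
Product: 17 3-{2-[(2S,3R)-2-(4-hydroxy-3-methoxyphenyl)-3-(hydroxymethyl)-7-methoxy-2,3-dihydrobenzofuran-5-yl]-7-methoxybenzofuran-5-yl}propan-1-ol (target)
Conditions: H2 (1 atm), Pd/C (10% palladium on carbon), EtOAc/MeOH, rt, stopped at consumption of 16
Reagents that add atoms: none
Why: Hydrogenolysis of the primary aryl benzyl ether over palladium on carbon is much faster than cleavage of the hindered cyclic C2–O1 benzylic bond or saturation of the aromatic benzofuran, so the phenol should be released with both stereocentres and both heterocycles intact.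

**Compound list**

1 | [4-(benzyloxy)-3-methoxyphenyl]methanol | COc1cc(CO)ccc1OCc1ccccc1 | starting material
2 | 1-(benzyloxy)-4-(chloromethyl)-2-methoxybenzene | COc1cc(CCl)ccc1OCc1ccccc1 | intermediate
3 | 5-bromo-2-hydroxy-3-methoxybenzaldehyde | COc1cc(Br)cc(C=O)c1O | starting material
4 | 2-{[4-(benzyloxy)-3-methoxybenzyl]oxy}-5-bromo-3-methoxybenzaldehyde | COc1cc(COc2c(OC)cc(Br)cc2C=O)ccc1OCc1ccccc1 | intermediate
5 | 1-{[4-(benzyloxy)-3-methoxybenzyl]oxy}-4-bromo-2-methoxy-6-(2-methoxyethenyl)benzene (E/Z mixture) | COC=Cc1cc(Br)cc(OC)c1OCc1ccc(OCc2ccccc2)c(OC)c1 | intermediate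
6 | methyl 2-(2-{[4-(benzyloxy)-3-methoxybenzyl]oxy}-5-bromo-3-methoxyphenyl)acetate | COC(=O)Cc1cc(Br)cc(OC)c1OCc1ccc(OCc2ccccc2)c(OC)c1 | intermediate
7 | methyl 2-(2-{[4-(benzyloxy)-3-methoxybenzyl]oxy}-5-bromo-3-methoxyphenyl)-2-diazoacetate | COC(=O)C(=[N+]=[N-])c1cc(Br)cc(OC)c1OCc1ccc(OCc2ccccc2)c(OC)c1 | intermediate
8 | methyl (2S,3R)-2-[4-(benzyloxy)-3-methoxyphenyl]-5-bromo-7-methoxy-2,3-dihydrobenzofuran-3-carboxylate (cis, not isolated) | COc1cc([C@H]2Oc3c(OC)cc(Br)cc3[C@H]2C(=O)OC)ccc1OCc1ccccc1 | intermediate
9 | methyl (2S,3S)-2-[4-(benzyloxy)-3-methoxyphenyl]-5-bromo-7-methoxy-2,3-dihydrobenzofuran-3-carboxylate (trans) | COc1cc([C@H]2Oc3c(OC)cc(Br)cc3[C@@H]2C(=O)OC)ccc1OCc1ccccc1 | intermediate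
10 | {(2S,3R)-2-[4-(benzyloxy)-3-methoxyphenyl]-5-bromo-7-methoxy-2,3-dihydrobenzofuran-3-yl}methanol | COc1cc([C@H]2Oc3c(OC)cc(Br)cc3[C@@H]2CO)ccc1OCc1ccccc1 | intermediate
11 | {(2S,3R)-2-[4-(benzyloxy)-3-methoxyphenyl]-7-methoxy-5-[(trimethylsilyl)ethynyl]-2,3-dihydrobenzofuran-3-yl}methanol | COc1cc([C@H]2Oc3c(OC)cc(C#C[Si](C)(C)C)cc3[C@@H]2CO)ccc1OCc1ccccc1 | intermediate
12 | {(2S,3R)-2-[4-(benzyloxy)-3-methoxyphenyl]-5-ethynyl-7-methoxy-2,3-dihydrobenzofuran-3-yl}methanol | COc1cc([C@H]2Oc3c(OC)cc(C#C)cc3[C@@H]2CO)ccc1OCc1ccccc1 | intermediate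
13 | 4-(3-hydroxypropyl)-2-methoxyphenol (dihydroconiferyl alcohol) | COc1cc(CCCO)ccc1O | starting material
14 | 4-(3-hydroxypropyl)-2-iodo-6-methoxyphenol | COc1cc(CCCO)cc(I)c1O | intermediate
15 | 2-({(2S,3R)-2-[4-(benzyloxy)-3-methoxyphenyl]-3-(hydroxymethyl)-7-methoxy-2,3-dihydrobenzofuran-5-yl}ethynyl)-4-(3-hydroxypropyl)-6-methoxyphenol (not isolated) | COc1cc([C@H]2Oc3c(OC)cc(C#Cc4cc(CCCO)cc(OC)c4O)cc3[C@@H]2CO)ccc1OCc1ccccc1 | intermediate
16 | 3-{2-[(2S,3R)-2-[4-(benzyloxy)-3-methoxyphenyl]-3-(hydroxymethyl)-7-methoxy-2,3-dihydrobenzofuran-5-yl]-7-methoxybenzofuran-5-yl}propan-1-ol | COc1cc([C@H]2Oc3c(OC)cc(-c4cc5cc(CCCO)cc(OC)c5o4)cc3[C@@H]2CO)ccc1OCc1ccccc1 | intermediate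
17 | 3-{2-[(2S,3R)-2-(4-hydroxy-3-methoxyphenyl)-3-(hydroxymethyl)-7-methoxy-2,3-dihydrobenzofuran-5-yl]-7-methoxybenzofuran-5-yl}propan-1-ol | COc1cc([C@H]2Oc3c(OC)cc(-c4cc5cc(CCCO)cc(OC)c5o4)cc3[C@@H]2CO)ccc1O | target

**Step count**

Total steps: 12. Longest linear sequence: 11 (steps 1–9, 11, 12); step 10 makes the second fragment.

**Steps most likely to fail**

Step 6. The catalyst may not discriminate well enough between the two enantiotopic C–H bonds, because the C7 methoxy group next to O1 twists the benzyloxy arm out of the ring B plane. Configuration at C2 could also erode through reversible ring opening of the ester enolate during the methoxide equilibration. The fallback replaces catalyst-only control by auxiliary-plus-catalyst control, which gives separable diastereomers and needs no base equilibration. It sets out from 6. Saponification (LiOH, THF/H2O) should give 2-(2-{[4-(benzyloxy)-3-methoxybenzyl]oxy}-5-bromo-3-methoxyphenyl)acetic acid F1. Carbodiimide coupling (EDC·HCl, DMAP, CH2Cl2) with (S)-2-hydroxy-1-(pyrrolidin-1-yl)propan-1-one should give the lactamide ester F2. Diazo transfer as in step 5 should give the diazo ester F3. Rh2(DOSP)4 {dirhodium tetrakis[N-(4-dodecylbenzenesulfonyl)prolinate], divalent rhodium; enantiomer chosen to match the auxiliary} in CH2Cl2 is then expected to give the trans (2S,3S) lactamide ester F4 directly by matched double stereodifferentiation, and the minor diastereomer would be removed by chromatography. The auxiliary is taken to give 2S with its matched catalyst; both antipodes of each are available if the auxiliary's sense proves opposite. LiBH4 in THF cleaves the auxiliary reductively, and the sequence comes back to the route at 10.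

Step 4. The chromium oxidant may cleave the enol ether double bond back to aldehyde 4, or oxidise further at the activated benzylic carbon, instead of giving clean hydride shift to the ester. The fallback separates hydrolysis from oxidation and sets out from 5. Brief treatment with 1 M HCl in THF at rt should give 2-(2-{[4-(benzyloxy)-3-methoxybenzyl]oxy}-5-bromo-3-methoxyphenyl)acetaldehyde F5. Pinnick oxidation (NaClO2, NaH2PO4, 2-methyl-2-butene, t-BuOH/H2O) should give the arylacetic acid F1, the same compound that carries this label in the fallback to step 6. Methylation (MeI, K2CO3, DMF) brings the sequence back to the route at 6.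

Step 11. The electron-rich terminal alkyne may homocouple oxidatively under copper catalysis, and the cyclisation may stall at the alkynylphenol. The fallback builds the benzofuran on the small fragment first and joins the halves by C–H arylation, so alkyne 12 is no longer needed. It sets out from 14 and 10. Coupling/cyclisation of 14 with ethynyltrimethylsilane (PdCl2(PPh3)2, CuI, Et3N, DMF, 60 °C) should give 3-[7-methoxy-2-(trimethylsilyl)benzofuran-5-yl]propan-1-ol F6. Desilylation with Bu4NF in THF should give 3-(7-methoxybenzofuran-5-yl)propan-1-ol F7. Direct C2–H arylation of F7 with aryl bromide 10 by concerted metalation–deprotonation (Pd(OAc)2, PCy3·HBF4, pivalic acid, K2CO3, DMA, 100 °C) comes back to the route at 16.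

**Further compounds**

F1 | step 6 | 2-(2-{[4-(benzyloxy)-3-methoxybenzyl]oxy}-5-bromo-3-methoxyphenyl)acetic acid | OC(=O)Cc1cc(Br)cc(OC)c1OCc1ccc(OCc2ccccc2)c(OC)c1
F2 | step 6 | (S)-1-oxo-1-(pyrrolidin-1-yl)propan-2-yl 2-(2-{[4-(benzyloxy)-3-methoxybenzyl]oxy}-5-bromo-3-methoxyphenyl)acetate | C[C@H](OC(=O)Cc1cc(Br)cc(OC)c1OCc1ccc(OCc2ccccc2)c(OC)c1)C(=O)N1CCCC1
F3 | step 6 | (S)-1-oxo-1-(pyrrolidin-1-yl)propan-2-yl 2-(2-{[4-(benzyloxy)-3-methoxybenzyl]oxy}-5-bromo-3-methoxyphenyl)-2-diazoacetate | C[C@H](OC(=O)C(=[N+]=[N-])c1cc(Br)cc(OC)c1OCc1ccc(OCc2ccccc2)c(OC)c1)C(=O)N1CCCC1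
F4 | step 6 | (S)-1-oxo-1-(pyrrolidin-1-yl)propan-2-yl (2S,3S)-2-[4-(benzyloxy)-3-methoxyphenyl]-5-bromo-7-methoxy-2,3-dihydrobenzofuran-3-carboxylate (trans) | COc1cc([C@H]2Oc3c(OC)cc(Br)cc3[C@@H]2C(=O)O[C@@H](C)C(=O)N4CCCC4)ccc1OCc1ccccc1
F5 | step 4 | 2-(2-{[4-(benzyloxy)-3-methoxybenzyl]oxy}-5-bromo-3-methoxyphenyl)acetaldehyde | O=CCc1cc(Br)cc(OC)c1OCc1ccc(OCc2ccccc2)c(OC)c1
F6 | step 11 | 3-[7-methoxy-2-(trimethylsilyl)benzofuran-5-yl]propan-1-ol | COc1cc(CCCO)cc2cc([Si](C)(C)C)oc12
F7 | step 11 | 3-(7-methoxybenzofuran-5-yl)propan-1-ol | COc1cc(CCCO)cc2ccoc12
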